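**Plan**

Ring A (a1 OMe, a2 H, a3 OH, a4 and a6 4-hydroxybenzyl, a5 CH2CH2-ring B) is cut at a1–a2 and a1–a6. a1 is carbon monoxide; a2–a6 are the chain of a 3-pivaloyloxy-1,4-enyne whose terminal alkyne CH is a2.
The enyne is cut at a3–a4 (ethynyl Grignard on an enone), at a5=a6 (Horner–Wadsworth–Emmons) and at a4–a5 (acylation of a lithiated phosphonate). Ring B is cut at its two aryl–CH2 bonds.
Forward: ring B bromide, propylphosphonate, β-ketophosphonate, (E)-enone, tertiary propargylic pivalate, then rhodium/CO closes ring A, the only ring that is built.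
The free a1 hydroxyl is then methylated, the a3 pivalate cleaved and four benzyl ethers hydrogenolysed.
The target has no stereocentre; the one stereochemical element, the E geometry of a5=a6, comes from the olefination, and racemic centres of intermediates are erased later.

Key step: step 11

Remark: compounds 4, 14, 17 and 19 are racemic and their stereocentres disappear later; 3, 7 and 16 are taken as commercial THF solutions.

**Step 1**
Reactants: 1 4-bromo-2-hydroxybenzaldehyde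
Product: 2 2-(benzyloxy)-4-bromobenzaldehyde
Conditions: BnBr, K2CO3, DMF, rt
Reagents that add atoms: benzyl bromide, BrCc1ccccc1
Why: Williamson etherification of the phenoxide, to which the aldehyde and the aryl bromide are inert.

**Step 2**
Reactants: 2 2-(benzyloxy)-4-bromobenzaldehyde; 3 4-(benzyloxy)phenylmagnesium bromide
Product: 4 [2-(benzyloxy)-4-bromophenyl][4-(benzyloxy)phenyl]methanol (racemic)
Conditions: THF, 0 °C; aq NH4Cl
Reagents that add atoms: none
Why: Grignard addition to the aldehyde is much faster at 0 °C than halogen–magnesium exchange at the aryl bromide, and the racemic carbinol centre is removed in step 3.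

**Step 3**
Reactants: 4 [2-(benzyloxy)-4-bromophenyl][4-(benzyloxy)phenyl]methanol
Product: 5 2-(benzyloxy)-1-[4-(benzyloxy)benzyl]-4-bromobenzene
Conditions: Et3SiH, CF3CO2H, CH2Cl2, 0 °C
Reagents that add atoms: none
Why: Ionic hydrogenation, in which the acid ionises the doubly alkoxy-stabilised benzhydrol and the silane delivers hydride, while aryl benzyl ethers and the bromide tolerate brief cold acid.

**Step 4**
Reactants: 5 2-(benzyloxy)-1-[4-(benzyloxy)benzyl]-4-bromobenzene; 6 diethyl allylphosphonate; 7 9-borabicyclo[3.3.1]nonane (9-BBN)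
Product: 9 diethyl {3-[3-(benzyloxy)-4-(4-(benzyloxy)benzyl)phenyl]propyl}phosphonate, via alkylborane 8 (not isolated)
Conditions: 6, 9-BBN, THF, 0 °C to rt; then 5, PdCl2(dppf), aq K3PO4, DMF, 60 °C
Reagents that add atoms: none
Why: Anti-Markovnikov hydroboration of the terminal alkene followed by B-alkyl Suzuki–Miyaura coupling (oxidative addition of the aryl bromide to zerovalent palladium), with phosphonate and benzyl ethers as spectators.

**Step 5**
Reactants: 10 [4-(benzyloxy)phenyl]acetic acid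
Product: 11 2-[4-(benzyloxy)phenyl]-N-methoxy-N-methylacetamide
Conditions: MeNHOMe·HCl, EDC·HCl, N-methylmorpholine, CH2Cl2, 0 °C to rt
Reagents that add atoms: N,O-dimethylhydroxylamine hydrochloride, CNOC.Cl
Why: Carbodiimide-mediated amide coupling to the Weinreb amide, which serves both as acyl donor (step 7) and as aldehyde precursor (step 6).

**Step 6**
Reactants: 11 2-[4-(benzyloxy)phenyl]-N-methoxy-N-methylacetamide
Product: 12 [4-(benzyloxy)phenyl]acetaldehyde
Conditions: DIBAL-H, THF, −78 °C; aq Rochelle salt; used at once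
Reagents that add atoms: none
Why: Hydride reduction of a Weinreb amide stops at the chelated aluminium hemiaminal, so the sensitive arylacetaldehyde is released only on work-up and is not over-reduced.

**Step 7**
Reactants: 9 diethyl {3-[3-(benzyloxy)-4-(4-(benzyloxy)benzyl)phenyl]propyl}phosphonate; 11 2-[4-(benzyloxy)phenyl]-N-methoxy-N-methylacetamide
Product: 14 diethyl {1-[4-(benzyloxy)phenyl]-5-[3-(benzyloxy)-4-(4-(benzyloxy)benzyl)phenyl]-2-oxopentan-3-yl}phosphonate (racemic), via lithiated phosphonate 13 (not isolated)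
Conditions: LDA, THF, −78 °C; then 11, −78 to −20 °C; aq NH4Cl
Reagents that add atoms: LDA, [Li]N(C(C)C)C(C)C (supplies only the lithium of intermediate 13)
Why: Acylation of an α-lithiated alkylphosphonate by a Weinreb amide, whose chelated tetrahedral adduct survives until the quench so that the acidic β-ketophosphonate cannot consume a second equivalent of carbanion; the racemic C–P centre is lost in step 8.

**Step 8**
Reactants: 14 the β-ketophosphonate; 12 [4-(benzyloxy)phenyl]acetaldehyde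
Product: 15 (E)-1,5-bis[4-(benzyloxy)phenyl]-3-{2-[3-(benzyloxy)-4-(4-(benzyloxy)benzyl)phenyl]ethyl}pent-3-en-2-one
Conditions: Ba(OH)2, THF/H2O (40:1), 0 °C to rt
Reagents that add atoms: none
Why: Horner–Wadsworth–Emmons olefination, in which reversible addition of the phosphonate enolate and syn-elimination from the more stable adduct place the acyl group trans to the new CH2Ar group (E), the mild hydroxide base limiting enolisation of 12.

**Step 9**
Reactants: 15 the (E)-enone; 16 ethynylmagnesium bromide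
Product: 17 (E)-3-[4-(benzyloxy)benzyl]-6-[4-(benzyloxy)phenyl]-4-{2-[3-(benzyloxy)-4-(4-(benzyloxy)benzyl)phenyl]ethyl}hex-4-en-1-yn-3-ol (racemic)
Conditions: LaCl3·2LiCl, THF, 0 °C; aq NH4Cl
Reagents that add atoms: none
Why: 1,2-Addition of an alkynyl Grignard reagent to the enone carbonyl, with the lanthanum salt activating the carbonyl and suppressing enolisation at the benzylic α'-position; the tertiary centre is racemic and is erased in step 11.

**Step 10**
Reactants: 17 the tertiary propargylic alcohol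
Product: 19 (E)-3-[4-(benzyloxy)benzyl]-6-[4-(benzyloxy)phenyl]-4-{2-[3-(benzyloxy)-4-(4-(benzyloxy)benzyl)phenyl]ethyl}hex-4-en-1-yn-3-yl pivalate (racemic), via lithium alkoxide 18 (not isolated)
Conditions: LiHMDS, THF, −78 °C; then PivCl, −78 °C to rt
Reagents that add atoms: pivaloyl chloride, CC(C)(C)C(=O)Cl; LiHMDS, [Li]N([Si](C)(C)C)[Si](C)(C)C (supplies only the lithium of intermediate 18)
Why: O-Acylation of a preformed lithium alkoxide, the hydroxyl being deprotonated in preference to the alkyne C–H, which overcomes the slow amine-catalysed acylation expected for so hindered a tertiary carbinol.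

**Step 11**
Reactants: 19 the 3-pivaloyloxy-1,4-enyne; 20 carbon monoxide
Product: 23 2,4-bis[4-(benzyloxy)benzyl]-3-{2-[3-(benzyloxy)-4-(4-(benzyloxy)benzyl)phenyl]ethyl}-5-hydroxyphenyl pivalate, via dienylketene 21 (not isolated), via cyclohexadienone 22 (not isolated)
Conditions: [Rh(CO)2Cl]2 (5 mol%), CO (80 bar), CH2Cl2, 80 °C
Reagents that add atoms: none
Why: Monovalent rhodium binds the terminal alkyne, the pivalate carbonyl oxygen attacks the internal alkyne carbon a3 and the a4–O bond breaks, which moves the ester from a4 to a3 (1,2-acyloxy shift) and leaves an alkenyl rhodium carbene at a2. CO inserts into the carbene (a1–a2 bond) to give dienylketene 21, whose thermal disrotatory six-electron electrocyclisation joins a1 to a6 and gives cyclohexa-2,4-dienone 22, which tautomerises to the phenol. This is the known rhodium-catalysed (5+1) carbonylative benzannulation of 3-acyloxy-1,4-enynes to resorcinol monoesters. No stereocentre is formed, and the racemic centre at a4 becomes an aromatic carbon. The step needs a 1,2- and not a 1,3-acyloxy shift, which the unsubstituted alkyne terminus favours, and it needs a6 to reach the ketene carbon, which the E alkene secures by turning only hydrogen inward. The two oxygens emerge differentiated, free OH at a1 and ester at a3, as the target requires.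

**Step 12**
Reactants: 23 the resorcinol monopivalate
Product: 24 2,4-bis[4-(benzyloxy)benzyl]-3-{2-[3-(benzyloxy)-4-(4-(benzyloxy)benzyl)phenyl]ethyl}-5-methoxyphenyl pivalate
Conditions: MeI, K2CO3, acetone, rt
Reagents that add atoms: iodomethane, CI
Why: Williamson methylation of the only free phenol (a1), the hindered aryl pivalate being stable to carbonate in acetone.

**Step 13**
Reactants: 24 the methyl ether pivalate
Product: 25 2,4-bis[4-(benzyloxy)benzyl]-3-{2-[3-(benzyloxy)-4-(4-(benzyloxy)benzyl)phenyl]ethyl}-5-methoxyphenol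
Conditions: NaOMe, MeOH/THF, 50 °C; aq NH4Cl
Reagents that add atoms: none
Why: Transesterification of the aryl pivalate by methoxide frees the a3 phenol, while benzyl and methyl ethers are inert.

**Step 14**
Reactants: 25 the tetrabenzyl ether
Product: 26 2,4-bis(4-hydroxybenzyl)-3-{2-[3-hydroxy-4-(4-hydroxybenzyl)phenyl]ethyl}-5-methoxyphenol (CNP0207338.0)
Conditions: H2 (1 atm), Pd/C (palladium on carbon), EtOAc/MeOH, rt
Reagents that add atoms: none
Why: Catalytic hydrogenolysis cleaves the four benzyl aryl ethers, while the diarylmethane C–C bonds, the methyl ether and the arenes are not touched.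

**Compound list**

1 | 4-bromo-2-hydroxybenzaldehyde | O=Cc1ccc(Br)cc1O | starting material
2 | 2-(benzyloxy)-4-bromobenzaldehyde | O=Cc1ccc(Br)cc1OCc1ccccc1 | intermediate
3 | 4-(benzyloxy)phenylmagnesium bromide | Br[Mg]c1ccc(OCc2ccccc2)cc1 | starting material
4 | [2-(benzyloxy)-4-bromophenyl][4-(benzyloxy)phenyl]methanol, racemic | OC(c1ccc(OCc2ccccc2)cc1)c1ccc(Br)cc1OCc1ccccc1 | intermediate
5 | 2-(benzyloxy)-1-[4-(benzyloxy)benzyl]-4-bromobenzene | Brc1ccc(Cc2ccc(OCc3ccccc3)cc2)c(OCc2ccccc2)c1 | intermediate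
6 | diethyl allylphosphonate | C=CCP(=O)(OCC)OCC | starting material
7 | 9-borabicyclo[3.3.1]nonane (9-BBN) | B1C2CCCC1CCC2 | starting material
8 | diethyl [3-(9-borabicyclo[3.3.1]nonan-9-yl)propyl]phosphonate (not isolated) | CCOP(=O)(CCCB1C2CCCC1CCC2)OCC | intermediate
9 | diethyl {3-[3-(benzyloxy)-4-(4-(benzyloxy)benzyl)phenyl]propyl}phosphonate | CCOP(=O)(CCCc1ccc(Cc2ccc(OCc3ccccc3)cc2)c(OCc2ccccc2)c1)OCC | intermediate
10 | [4-(benzyloxy)phenyl]acetic acid | OC(=O)Cc1ccc(OCc2ccccc2)cc1 | starting material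
11 | 2-[4-(benzyloxy)phenyl]-N-methoxy-N-methylacetamide | CON(C)C(=O)Cc1ccc(OCc2ccccc2)cc1 | intermediate
12 | [4-(benzyloxy)phenyl]acetaldehyde | O=CCc1ccc(OCc2ccccc2)cc1 | intermediate
13 | 9 lithiated at the carbon next to phosphorus (not isolated) | CCOP(=O)(OCC)C([Li])CCc1ccc(Cc2ccc(OCc3ccccc3)cc2)c(OCc2ccccc2)c1 | intermediate
14 | diethyl {1-[4-(benzyloxy)phenyl]-5-[3-(benzyloxy)-4-(4-(benzyloxy)benzyl)phenyl]-2-oxopentan-3-yl}phosphonate, racemic | CCOP(=O)(OCC)C(CCc1ccc(Cc2ccc(OCc3ccccc3)cc2)c(OCc2ccccc2)c1)C(=O)Cc1ccc(OCc2ccccc2)cc1 | intermediate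
15 | (E)-1,5-bis[4-(benzyloxy)phenyl]-3-{2-[3-(benzyloxy)-4-(4-(benzyloxy)benzyl)phenyl]ethyl}pent-3-en-2-one | O=C(Cc1ccc(OCc2ccccc2)cc1)/C(CCc1ccc(Cc2ccc(OCc3ccccc3)cc2)c(OCc2ccccc2)c1)=C/Cc1ccc(OCc2ccccc2)cc1 | intermediate
16 | ethynylmagnesium bromide | C#C[Mg]Br | starting material
17 | (E)-3-[4-(benzyloxy)benzyl]-6-[4-(benzyloxy)phenyl]-4-{2-[3-(benzyloxy)-4-(4-(benzyloxy)benzyl)phenyl]ethyl}hex-4-en-1-yn-3-ol, racemic | C#CC(O)(Cc1ccc(OCc2ccccc2)cc1)/C(CCc1ccc(Cc2ccc(OCc3ccccc3)cc2)c(OCc2ccccc2)c1)=C/Cc1ccc(OCc2ccccc2)cc1 | intermediate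
18 | lithium alkoxide of 17 (not isolated) | C#CC(O[Li])(Cc1ccc(OCc2ccccc2)cc1)/C(CCc1ccc(Cc2ccc(OCc3ccccc3)cc2)c(OCc2ccccc2)c1)=C/Cc1ccc(OCc2ccccc2)cc1 | intermediate
19 | pivalate of 17, the racemic tertiary 3-pivaloyloxy-1,4-enyne with E alkene | C#CC(Cc1ccc(OCc2ccccc2)cc1)(OC(=O)C(C)(C)C)/C(CCc1ccc(Cc2ccc(OCc3ccccc3)cc2)c(OCc2ccccc2)c1)=C/Cc1ccc(OCc2ccccc2)cc1 | intermediate
20 | carbon monoxide | [C-]#[O+] | starting material
21 | dienylketene O=C(a1)=CH(a2)–C(OPiv)(a3)=C(CH2Ar)(a4)–C(CH2CH2-ring B)(a5)=CH(a6)–CH2Ar, a2 and a5 cis across a3=a4, a4 and CH2Ar trans across a5=a6 (not isolated) | O=C=C/C(OC(=O)C(C)(C)C)=C(Cc1ccc(OCc2ccccc2)cc1)\C(CCc1ccc(Cc2ccc(OCc3ccccc3)cc2)c(OCc2ccccc2)c1)=C\Cc1ccc(OCc2ccccc2)cc1 | intermediate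
22 | cyclohexa-2,4-dien-1-one tautomer of 23 with sp3 carbon a6, racemic (not isolated) | O=C1C=C(OC(=O)C(C)(C)C)C(Cc2ccc(OCc3ccccc3)cc2)=C(CCc2ccc(Cc3ccc(OCc4ccccc4)cc3)c(OCc3ccccc3)c2)C1Cc1ccc(OCc2ccccc2)cc1 | intermediate
23 | 2,4-bis[4-(benzyloxy)benzyl]-3-{2-[3-(benzyloxy)-4-(4-(benzyloxy)benzyl)phenyl]ethyl}-5-hydroxyphenyl pivalate | Oc1cc(OC(=O)C(C)(C)C)c(Cc2ccc(OCc3ccccc3)cc2)c(CCc2ccc(Cc3ccc(OCc4ccccc4)cc3)c(OCc3ccccc3)c2)c1Cc1ccc(OCc2ccccc2)cc1 | intermediate
24 | 2,4-bis[4-(benzyloxy)benzyl]-3-{2-[3-(benzyloxy)-4-(4-(benzyloxy)benzyl)phenyl]ethyl}-5-methoxyphenyl pivalate | COc1cc(OC(=O)C(C)(C)C)c(Cc2ccc(OCc3ccccc3)cc2)c(CCc2ccc(Cc3ccc(OCc4ccccc4)cc3)c(OCc3ccccc3)c2)c1Cc1ccc(OCc2ccccc2)cc1 | intermediate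
25 | 2,4-bis[4-(benzyloxy)benzyl]-3-{2-[3-(benzyloxy)-4-(4-(benzyloxy)benzyl)phenyl]ethyl}-5-methoxyphenol | COc1cc(O)c(Cc2ccc(OCc3ccccc3)cc2)c(CCc2ccc(Cc3ccc(OCc4ccccc4)cc3)c(OCc3ccccc3)c2)c1Cc1ccc(OCc2ccccc2)cc1 | intermediate
26 | 2,4-bis(4-hydroxybenzyl)-3-{2-[3-hydroxy-4-(4-hydroxybenzyl)phenyl]ethyl}-5-methoxyphenol | COc1cc(O)c(Cc2ccc(O)cc2)c(CCc2ccc(Cc3ccc(O)cc3)c(O)c2)c1Cc1ccc(O)cc1 | target

**Totals**

Total step count: 14. Longest linear sequence: 12 steps (steps 1–4 and 7–14); steps 5 and 6 are a two-step branch.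

**Steps most likely to fail**

1. Step 11. The tertiary pivalate, which is both allylic and propargylic, may ionise or undergo a 1,3-acyloxy shift faster than the 1,2-shift, leading to elimination or allenyl ester chemistry. Crowding around a4–a6 may also slow the electrocyclisation so that the ketene is diverted.

   Fallback (sets out from phosphonate 9 and aldehyde 12, returns at 25): ring A is closed by the same a1–a6 electrocyclisation of a dienylketene, but a1 comes from a Wolff rearrangement and a2/a3 from an alkoxyacetylene (Danheiser benzannulation). Commercial 3-[4-(benzyloxy)phenyl]propanoic acid is coupled as in step 5 to give 3-[4-(benzyloxy)phenyl]-N-methoxy-N-methylpropanamide F1. Lithiated 9 (13) is acylated with it as in step 7 to give diethyl {1-[4-(benzyloxy)phenyl]-6-[3-(benzyloxy)-4-(4-(benzyloxy)benzyl)phenyl]-3-oxohexan-4-yl}phosphonate F2. Olefination with 12 as in step 8 gives (E)-1,6-bis[4-(benzyloxy)phenyl]-4-{2-[3-(benzyloxy)-4-(4-(benzyloxy)benzyl)phenyl]ethyl}hex-4-en-3-one F3. Kinetic deprotonation at the saturated methylene next to the carbonyl (LiHMDS, −78 °C) and trapping with 2,2,2-trifluoroethyl trifluoroacetate gives the 2-trifluoroacetyl derivative of F3 F4 (not isolated). Diazo transfer with MsN3 and Et3N then gives (E)-2-diazo-1,6-bis[4-(benzyloxy)phenyl]-4-{2-[3-(benzyloxy)-4-(4-(benzyloxy)benzyl)phenyl]ethyl}hex-4-en-3-one F5. Irradiation of F5 in the presence of methoxyacetylene F6 (prepared from chloroacetaldehyde dimethyl acetal and NaNH2), followed by warming to 80 °C, should give a phenol by Wolff rearrangement, ketene–alkyne cycloaddition, four-electron ring opening and six-electron closure. That phenol has OH on the former ketene carbon, H on the neighbouring carbon and OMe meta to OH. Because a4 and a6 carry the same 4-(benzyloxy)benzyl group, it is 25, and step 14 follows.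

2. Step 8. The arylacetaldehyde may enolise and condense with itself while the α-branched phosphonate anion adds slowly. The base may also move the new double bond out of conjugation toward the aryl ring or erode the E geometry.

   Fallback (sets out from aldehyde 12, Grignard reagent 16 and bromide 5, returns at 15): the trisubstituted alkene is made from an alkyne by anti hydrometalation and cross-coupling, so no olefination of 12 is needed. Addition of 16 to 12 gives 1-[4-(benzyloxy)phenyl]but-3-yn-2-ol F7. Coupling of its alkyne C–H with commercial 4-(benzyloxy)benzyl chloride (copper iodide CuI, Cs2CO3, NaI, DMF) gives 1,5-bis[4-(benzyloxy)phenyl]pent-3-yn-2-ol F8. Hydroxyl-directed trans-hydrostannation (Bu3SnH, [Cp*RuCl]4, CH2Cl2) puts tin on the alkyne carbon next to the carbinol and hydrogen anti to it, giving (Z)-1,5-bis[4-(benzyloxy)phenyl]-3-(tributylstannyl)pent-3-en-2-ol F9. I2 converts it with retention into (Z)-1,5-bis[4-(benzyloxy)phenyl]-3-iodopent-3-en-2-ol F10. Separately, 5 and potassium vinyltrifluoroborate (PdCl2(dppf), Cs2CO3, THF/H2O) give 2-(benzyloxy)-1-[4-(benzyloxy)benzyl]-4-vinylbenzene F11. Hydroboration with 9-BBN gives 9-{2-[3-(benzyloxy)-4-(4-(benzyloxy)benzyl)phenyl]ethyl}-9-borabicyclo[3.3.1]nonane F12 (not isolated). B-alkyl Suzuki coupling of F12 with F10 (PdCl2(dppf), Cs2CO3, DMF/H2O) gives (E)-1,5-bis[4-(benzyloxy)phenyl]-3-{2-[3-(benzyloxy)-4-(4-(benzyloxy)benzyl)phenyl]ethyl}pent-3-en-2-ol F13. Dess–Martin oxidation of F13 gives 15.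

3. Step 7. Proton transfer from the acidic benzylic methylene of amide 11 to the lithiated phosphonate may compete with carbonyl addition, returning 9 and enolised amide.

   Fallback (sets out from lithiated phosphonate 13 and aldehyde 12, returns at 14): addition to the far more electrophilic aldehyde at −78 °C should outrun proton transfer and give diethyl {1-[4-(benzyloxy)phenyl]-5-[3-(benzyloxy)-4-(4-(benzyloxy)benzyl)phenyl]-2-hydroxypentan-3-yl}phosphonate F14 as a diastereomer mixture. Dess–Martin oxidation of F14 gives 14.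

**Further compounds**

F1 | step 11 | 3-[4-(benzyloxy)phenyl]-N-methoxy-N-methylpropanamide | CON(C)C(=O)CCc1ccc(OCc2ccccc2)cc1
F2 | step 11 | diethyl {1-[4-(benzyloxy)phenyl]-6-[3-(benzyloxy)-4-(4-(benzyloxy)benzyl)phenyl]-3-oxohexan-4-yl}phosphonate, racemic | CCOP(=O)(OCC)C(CCc1ccc(Cc2ccc(OCc3ccccc3)cc2)c(OCc2ccccc2)c1)C(=O)CCc1ccc(OCc2ccccc2)cc1
F3 | step 11 | (E)-1,6-bis[4-(benzyloxy)phenyl]-4-{2-[3-(benzyloxy)-4-(4-(benzyloxy)benzyl)phenyl]ethyl}hex-4-en-3-one | O=C(CCc1ccc(OCc2ccccc2)cc1)/C(CCc1ccc(Cc2ccc(OCc3ccccc3)cc2)c(OCc2ccccc2)c1)=C/Cc1ccc(OCc2ccccc2)cc1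
F4 | step 11 | 2-trifluoroacetyl derivative of F3, racemic (not isolated) | O=C(C(Cc1ccc(OCc2ccccc2)cc1)C(=O)C(F)(F)F)/C(CCc1ccc(Cc2ccc(OCc3ccccc3)cc2)c(OCc2ccccc2)c1)=C/Cc1ccc(OCc2ccccc2)cc1
F5 | step 11 | (E)-2-diazo-1,6-bis[4-(benzyloxy)phenyl]-4-{2-[3-(benzyloxy)-4-(4-(benzyloxy)benzyl)phenyl]ethyl}hex-4-en-3-one | [N-]=[N+]=C(Cc1ccc(OCc2ccccc2)cc1)C(=O)/C(CCc1ccc(Cc2ccc(OCc3ccccc3)cc2)c(OCc2ccccc2)c1)=C/Cc1ccc(OCc2ccccc2)cc1
F6 | step 11 | methoxyacetylene | COC#C
F7 | step 8 | 1-[4-(benzyloxy)phenyl]but-3-yn-2-ol, racemic | C#CC(O)Cc1ccc(OCc2ccccc2)cc1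
F8 | step 8 | 1,5-bis[4-(benzyloxy)phenyl]pent-3-yn-2-ol, racemic | OC(Cc1ccc(OCc2ccccc2)cc1)C#CCc1ccc(OCc2ccccc2)cc1
F9 | step 8 | (Z)-1,5-bis[4-(benzyloxy)phenyl]-3-(tributylstannyl)pent-3-en-2-ol, racemic | OC(Cc1ccc(OCc2ccccc2)cc1)/C(=C/Cc1ccc(OCc2ccccc2)cc1)[Sn](CCCC)(CCCC)CCCC
F10 | step 8 | (Z)-1,5-bis[4-(benzyloxy)phenyl]-3-iodopent-3-en-2-ol, racemic | OC(Cc1ccc(OCc2ccccc2)cc1)/C(I)=C/Cc1ccc(OCc2ccccc2)cc1
F11 | step 8 | 2-(benzyloxy)-1-[4-(benzyloxy)benzyl]-4-vinylbenzene | C=Cc1ccc(Cc2ccc(OCc3ccccc3)cc2)c(OCc2ccccc2)c1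
F12 | step 8 | 9-{2-[3-(benzyloxy)-4-(4-(benzyloxy)benzyl)phenyl]ethyl}-9-borabicyclo[3.3.1]nonane (not isolated) | B1(CCc2ccc(Cc3ccc(OCc4ccccc4)cc3)c(OCc3ccccc3)c2)C2CCCC1CCC2
F13 | step 8 | (E)-1,5-bis[4-(benzyloxy)phenyl]-3-{2-[3-(benzyloxy)-4-(4-(benzyloxy)benzyl)phenyl]ethyl}pent-3-en-2-ol, racemic | OC(Cc1ccc(OCc2ccccc2)cc1)/C(CCc1ccc(Cc2ccc(OCc3ccccc3)cc2)c(OCc2ccccc2)c1)=C/Cc1ccc(OCc2ccccc2)cc1
F14 | step 7 | diethyl {1-[4-(benzyloxy)phenyl]-5-[3-(benzyloxy)-4-(4-(benzyloxy)benzyl)phenyl]-2-hydroxypentan-3-yl}phosphonate, diastereomer mixture | CCOP(=O)(OCC)C(CCc1ccc(Cc2ccc(OCc3ccccc3)cc2)c(OCc2ccccc2)c1)C(O)Cc1ccc(OCc2ccccc2)cc1
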